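**Retrosynthetic overview**

- The target is 3α-angeloyloxy-4α-acetoxy-11-hydroxy-5αH-eudesm-6-en-8-one (eudesmane numbering: ring A = C1–C5 and C10, ring B = C5–C10, C14 on C10, C15 on C4, C11 on C7). The strategy rests on ring B, a cyclohexene with its alkene at C6=C7, the C11 carbinol on C7 and the quaternary C10 (C14 methyl and C1) next to the C5–H stereocentre.
- Late stage: the silyl group on O11 is removed, the C8 ketone comes from allylic oxidation of the C6=C7 alkene, and the two esters come from stepwise acylation of a cis-3α,4α-diol.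
- Ring A: the diol comes from a C1=C2–C3=O enone by C4 methylation, α-face enolate hydroxylation, C1=C2 hydrogenation and C3 reduction. The enone comes from aldol condensation of a keto aldehyde (C2 methyl ketone onto the C1 aldehyde).
- Ring B: exo, enantioselective Diels–Alder reaction of an (E)-2,4-disubstituted diene (C5–C8) with methacrolein (C9, C10, C14, C1), forming C5–C10 and C8–C9. The diene comes from an enyne cross-metathesis.
- Ring order: ring B first (cycloaddition), ring A second (aldol condensation).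

Key step: step 5

Assumption: the catalyst is taken to show the same sense of induction as in exo cycloadditions of 2-substituted acroleins with cyclopentadiene, which calls for the (R)-catalyst here; were the opposite sense found, the (S)-catalyst would be used with no other change.

**Route**

Step 1
Reactants: 1 2-methylbut-3-yn-2-ol
Product: 2 triethyl[(2-methylbut-3-yn-2-yl)oxy]silane
Conditions: Et3SiCl, imidazole, DMAP (cat.), DMF, 0 °C to rt
Reagents that add atoms: chlorotriethylsilane, CC[Si](Cl)(CC)CC
Why: Silylation of an unhindered propargylic tertiary alcohol; the silyl ether masks the C11 hydroxyl for the metathesis, the Lewis acid step and the enolate chemistry.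

Step 2
Reactants: 3 ethyl (2-methyl-1,3-dioxolan-2-yl)acetate
Product: 4 (2-methyl-1,3-dioxolan-2-yl)acetaldehyde
Conditions: i-Bu2AlH (1.05 equiv), CH2Cl2, −78 °C; aq. KNaC4H4O6 (potassium sodium tartrate)
Reagents that add atoms: none
Why: Partial reduction of an ester at low temperature; the aluminium hemiacetal, held by a ketal oxygen, should persist until work-up and then release the aldehyde.

Step 3
Reactants: 4 (2-methyl-1,3-dioxolan-2-yl)acetaldehyde
Product: 5 2-methyl-2-(prop-2-en-1-yl)-1,3-dioxolane
Conditions: Ph3PCH3Br, KOt-Bu, THF, 0 °C to rt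
Reagents that add atoms: methyltriphenylphosphonium bromide, C[P+](c1ccccc1)(c1ccccc1)c1ccccc1.[Br-]
Why: Wittig methylenation; the non-stabilised ylide should add to the aldehyde faster than it deprotonates it, and the ketal is inert to base.

Step 4
Reactants: 2 triethyl[(2-methylbut-3-yn-2-yl)oxy]silane; 5 2-methyl-2-(prop-2-en-1-yl)-1,3-dioxolane
Product: 7 (E)-triethyl{[2-methyl-3-methylidene-6-(2-methyl-1,3-dioxolan-2-yl)hex-4-en-2-yl]oxy}silane, via silyloxy butadiene 6 (not isolated)
Conditions: second-generation Grubbs catalyst (H2IMes)(PCy3)Cl2Ru=CHPh (5 mol%), ethylene (1 atm), 5 (3 equiv), CH2Cl2, 40 °C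
Reagents that add atoms: ethylene, C=C
Why: Enyne cross-metathesis: ethylene–alkyne metathesis gives the 2-substituted butadiene 6, whose unhindered vinyl group then undergoes reversible cross-metathesis with 5, so the internal methylidene stays intact and the new CH=CH bond should settle in the thermodynamically preferred (E) geometry.

Step 5
Reactants: 7 (E)-triethyl{[2-methyl-3-methylidene-6-(2-methyl-1,3-dioxolan-2-yl)hex-4-en-2-yl]oxy}silane; 8 methacrolein
Product: 9 (1R,2R)-1-methyl-2-[(2-methyl-1,3-dioxolan-2-yl)methyl]-4-[2-(triethylsilyloxy)propan-2-yl]cyclohex-3-ene-1-carbaldehyde (CHO trans to the C2 side chain)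
Conditions: (R)-1-(2-methylphenyl)-3,3-diphenyltetrahydro-1H,3H-pyrrolo[1,2-c][1,3,2]oxazaborole (20 mol%), HN(SO2CF3)2 (17 mol%), 8 (3 equiv), CH2Cl2, −78 to −40 °C
Reagents that add atoms: none
Why: Catalyst-bound s-trans methacrolein (boron on the formyl oxygen) reacts with the s-cis diene in a concerted, asynchronous [4+2] cycloaddition, the closest known reaction type being the oxazaborolidinium-catalysed Diels–Alder reaction of 2-substituted acroleins with acyclic 1,3-dienes. Ring B closes as a six-membered ring by the intermolecular annulation that joins C5 to C10 and C8 to C9. C10 is set by the catalyst, which shields one face of the enal so that C5 adds to the face that places the C14 methyl β and the formyl group α. C5 is set relative to C10 by the exo (formyl-out) topology on the (E)-diene, which should be preferred because the endo alternative pushes the catalyst-laden formyl group under C6 and against the C5 side chain; it leaves CHO trans to the C4 chain, as the trans ring fusion requires. Regioselectivity is secured twice over, since the C5 alkyl terminus and the C7 branch both direct the enal α-carbon to C5, and the bulky C7 substituent also favours the reactive s-cis conformer. Exo and enantiofacial selectivity are the selectivities the step needs.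

Step 6
Reactants: 9 the Diels–Alder aldehyde
Product: 10 (1R,2R)-1-methyl-2-(2-oxopropyl)-4-[2-(triethylsilyloxy)propan-2-yl]cyclohex-3-ene-1-carbaldehyde
Conditions: PPTS (cat.), acetone–H2O (10:1), 50 °C
Reagents that add atoms: water, O
Why: Acid-catalysed ketal hydrolysis under buffered conditions that a tertiary triethylsilyl ether should tolerate; the aldehyde has no α-hydrogen and cannot epimerise.

Step 7
Reactants: 10 the keto aldehyde
Product: 12 11-(triethylsilyloxy)-15-nor-5αH-eudesma-1,6-dien-3-one (10β-methyl, trans ring fusion), via β-hydroxy ketone 11 (not isolated)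
Conditions: KOH (0.5 equiv), MeOH, 0 °C to rt
Reagents that add atoms: none
Why: Intramolecular aldol condensation (6-enolendo-exo-trig): only the methyl enolate of the ketone can reach the non-enolisable aldehyde through a six-membered transition state, and dehydration of 11 gives the C1=C2 enone and closes ring A.

Step 8
Reactants: 12 the ring A enone
Product: 14 4α-methyl-11-(triethylsilyloxy)-5αH-eudesma-1,6-dien-3-one (C4 epimer mixture tolerated), via lithium dienolate 13 (not isolated)
Conditions: LiN(i-Pr)2 (1.1 equiv), THF, −78 °C; MeI, −78 to −40 °C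
Reagents that add atoms: iodomethane, CI
Why: Kinetic α′-deprotonation of the enone can occur only at C4 (C10 is quaternary, so no γ-enolisation), and the cross-conjugated enolate is methylated, mainly anti to the C14 methyl; this centre is erased in the next step.

Step 9
Reactants: 14 the 4-methyl enone
Product: 16 4α-hydroxy-11-(triethylsilyloxy)-5αH-eudesma-1,6-dien-3-one (4β-methyl), via potassium dienolate 15 (not isolated)
Conditions: KN(SiMe3)2 (1.2 equiv), THF, −78 °C; 2-(phenylsulfonyl)-3-phenyloxaziridine; AcOH, −78 °C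
Reagents that add atoms: 2-(phenylsulfonyl)-3-phenyloxaziridine, O=S(=O)(c1ccccc1)N1OC1c1ccccc1
Why: Enolate hydroxylation with the Davis oxaziridine: the tetrasubstituted C3=C4 enolate should be attacked at C4 from the α face, anti to the axial C14 methyl that overhangs the β face, which sets C4 (4α-OH, 4β-CH3).

Step 10
Reactants: 16 the α′-hydroxy enone
Product: 17 4α-hydroxy-11-(triethylsilyloxy)-5αH-eudesm-6-en-3-one
Conditions: H2 (1 atm), RhCl(PPh3)3 (10 mol%), benzene, rt
Reagents that add atoms: none
Why: Homogeneous hydrogenation should saturate the disubstituted C1=C2 bond and leave the hindered trisubstituted C6=C7 bond and the allylic silyl ether untouched.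

Step 11
Reactants: 17 the saturated ketol
Product: 18 11-(triethylsilyloxy)-5αH-eudesm-6-ene-3α,4α-diol
Conditions: LiBH(s-Bu)3 (2.5 equiv), THF, −78 °C; then aq. NaOH, H2O2, 0 °C
Reagents that add atoms: none
Why: Bulky hydride reduction: the reagent should approach C3 along the equatorial trajectory, avoiding the axial 1α-H and 5α-H, as in tri-sec-butylborohydride reductions of 4,4-disubstituted 3-oxo terpenoids, which gives the axial 3α-alcohol cis to the 4α-hydroxyl.

Step 12
Reactants: 18 the cis-diol
Product: 19 4α-hydroxy-11-(triethylsilyloxy)-5αH-eudesm-6-en-3α-yl (Z)-2-methylbut-2-enoate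
Conditions: angelic acid, 2,4,6-trichlorobenzoyl chloride, Et3N, toluene, rt; then 18, 80 °C
Reagents that add atoms: angelic acid, C/C=C(/C)C(=O)O
Why: Yamaguchi-type acylation through the mixed anhydride, a method that transfers the angeloyl group without (Z) to (E) isomerisation; only the secondary 3α-hydroxyl should react, the tertiary 4α-hydroxyl being too hindered.

Step 13
Reactants: 19 the 3-angelate
Product: 20 4α-acetoxy-11-(triethylsilyloxy)-5αH-eudesm-6-en-3α-yl (Z)-2-methylbut-2-enoate
Conditions: Ac2O, DMAP, Et3N, CH2Cl2, 40 °C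
Reagents that add atoms: acetic anhydride, CC(=O)OC(C)=O
Why: DMAP-catalysed acetylation of a tertiary alcohol (Steglich conditions); the conjugated angelate is a poor acyl donor, so migration to O4 should not compete.

Step 14
Reactants: 20 the diester
Product: 21 4α-acetoxy-8-oxo-11-(triethylsilyloxy)-5αH-eudesm-6-en-3α-yl (Z)-2-methylbut-2-enoate
Conditions: CrO3, 3,5-dimethylpyrazole, CH2Cl2, −20 °C
Reagents that add atoms: chromium trioxide, O=[Cr](=O)=O
Why: Allylic oxidation with the CrO3–3,5-dimethylpyrazole complex: C8 is the only allylic methylene of the C6=C7 alkene, the other allylic site (C5–H) being tertiary, flanked by two quaternary carbons and deactivated by the β-acetoxy group, and the electron-poor angelate alkene should not be attacked.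

Step 15
Reactants: 21 the silylated enone
Product: 22 (3R,4S,5R,10R)-4-acetoxy-11-hydroxy-8-oxoeudesm-6-en-3-yl (Z)-2-methylbut-2-enoate (target)
Conditions: HF·pyridine, pyridine, THF, 0 °C to rt
Reagents that add atoms: none
Why: Fluoride-mediated desilylation under mildly acidic conditions, which avoids base-induced vinylogous elimination of the C4 acetate through C5 and acyl migration.

**Compound list**

1 | 2-methylbut-3-yn-2-ol | CC(C)(O)C#C | starting material
2 | triethyl[(2-methylbut-3-yn-2-yl)oxy]silane | CC(C)(O[Si](CC)(CC)CC)C#C | intermediate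
3 | ethyl (2-methyl-1,3-dioxolan-2-yl)acetate | CCOC(=O)CC1(C)OCCO1 | starting material
4 | (2-methyl-1,3-dioxolan-2-yl)acetaldehyde | O=CCC1(C)OCCO1 | intermediate
5 | 2-methyl-2-(prop-2-en-1-yl)-1,3-dioxolane | C=CCC1(C)OCCO1 | intermediate
6 | triethyl[(2-methyl-3-methylidenepent-4-en-2-yl)oxy]silane | C=CC(=C)C(C)(C)O[Si](CC)(CC)CC | intermediate (not isolated)
7 | (E)-triethyl{[2-methyl-3-methylidene-6-(2-methyl-1,3-dioxolan-2-yl)hex-4-en-2-yl]oxy}silane | C=C(C(C)(C)O[Si](CC)(CC)CC)/C=C/CC1(C)OCCO1 | intermediate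
8 | methacrolein (2-methylprop-2-enal) | CC(=C)C=O | starting material
9 | (1R,2R)-1-methyl-2-[(2-methyl-1,3-dioxolan-2-yl)methyl]-4-[2-(triethylsilyloxy)propan-2-yl]cyclohex-3-ene-1-carbaldehyde | O=C[C@]1(C)CCC(C(C)(C)O[Si](CC)(CC)CC)=C[C@H]1CC2(C)OCCO2 | intermediate
10 | (1R,2R)-1-methyl-2-(2-oxopropyl)-4-[2-(triethylsilyloxy)propan-2-yl]cyclohex-3-ene-1-carbaldehyde | O=C[C@]1(C)CCC(C(C)(C)O[Si](CC)(CC)CC)=C[C@H]1CC(C)=O | intermediate
11 | 1-hydroxy-11-(triethylsilyloxy)-15-nor-5αH-eudesm-6-en-3-one (either configuration at C1) | O=C1CC(O)[C@]2(C)CCC(C(C)(C)O[Si](CC)(CC)CC)=C[C@H]2C1 | intermediate (not isolated)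
12 | 11-(triethylsilyloxy)-15-nor-5αH-eudesma-1,6-dien-3-one | O=C1C=C[C@]2(C)CCC(C(C)(C)O[Si](CC)(CC)CC)=C[C@H]2C1 | intermediate
13 | lithium 3,4-dienolate of 12 | [Li+].[O-]C=1C=C[C@]2(C)CCC(C(C)(C)O[Si](CC)(CC)CC)=C[C@H]2C=1 | intermediate (not isolated)
14 | 4α-methyl-11-(triethylsilyloxy)-5αH-eudesma-1,6-dien-3-one (expected major C4 epimer) | O=C1C=C[C@]2(C)CCC(C(C)(C)O[Si](CC)(CC)CC)=C[C@H]2[C@@H]1C | intermediate
15 | potassium 3,4-dienolate of 14 | [K+].[O-]C=1C=C[C@]2(C)CCC(C(C)(C)O[Si](CC)(CC)CC)=C[C@H]2C=1C | intermediate (not isolated)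
16 | 4α-hydroxy-11-(triethylsilyloxy)-5αH-eudesma-1,6-dien-3-one | O=C1C=C[C@]2(C)CCC(C(C)(C)O[Si](CC)(CC)CC)=C[C@H]2[C@]1(C)O | intermediate
17 | 4α-hydroxy-11-(triethylsilyloxy)-5αH-eudesm-6-en-3-one | O=C1CC[C@]2(C)CCC(C(C)(C)O[Si](CC)(CC)CC)=C[C@H]2[C@]1(C)O | intermediate
18 | 11-(triethylsilyloxy)-5αH-eudesm-6-ene-3α,4α-diol | O[C@@H]1CC[C@]2(C)CCC(C(C)(C)O[Si](CC)(CC)CC)=C[C@H]2[C@]1(C)O | intermediate
19 | 4α-hydroxy-11-(triethylsilyloxy)-5αH-eudesm-6-en-3α-yl (Z)-2-methylbut-2-enoate | C/C=C(/C)C(=O)O[C@@H]1CC[C@]2(C)CCC(C(C)(C)O[Si](CC)(CC)CC)=C[C@H]2[C@]1(C)O | intermediate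
20 | 4α-acetoxy-11-(triethylsilyloxy)-5αH-eudesm-6-en-3α-yl (Z)-2-methylbut-2-enoate | C/C=C(/C)C(=O)O[C@@H]1CC[C@]2(C)CCC(C(C)(C)O[Si](CC)(CC)CC)=C[C@H]2[C@]1(C)OC(C)=O | intermediate
21 | 4α-acetoxy-8-oxo-11-(triethylsilyloxy)-5αH-eudesm-6-en-3α-yl (Z)-2-methylbut-2-enoate | C/C=C(/C)C(=O)O[C@@H]1CC[C@]2(C)CC(=O)C(C(C)(C)O[Si](CC)(CC)CC)=C[C@H]2[C@]1(C)OC(C)=O | intermediate
22 | (3R,4S,5R,10R)-4-acetoxy-11-hydroxy-8-oxoeudesm-6-en-3-yl (Z)-2-methylbut-2-enoate | C/C=C(/C)C(=O)O[C@@H]1CC[C@]2(C)CC(=O)C(C(C)(C)O)=C[C@H]2[C@]1(C)OC(C)=O | target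

**Step count**

Total steps: 15. Longest linear sequence: 14 steps (3 to 22, steps 2 to 15); the branch from 1 joins at step 4.

**Steps most likely to fail**

1. Step 5 (Diels–Alder). The formyl group may add partly in the endo mode, or the ketal oxygens may compete for the boron centre, so that the C5/C10 relation is not set cleanly.
 Fallback, from 7 back to 9: the relative configuration is set by enolate alkylation instead of by cycloaddition topology.
 - Diene 7 is combined with 2,2,2-trifluoroethyl acrylate under the same class of oxazaborolidinium catalyst (enantiomer chosen for C5). The reliably endo cycloaddition should give the cis ester F1.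
 - F1 is enolised with LiN(i-Pr)2 at −78 °C, which erases C10, and alkylated with 4-methoxybenzyl chloromethyl ether anti to the C5 side chain to give the quaternary ester F2.
 - LiAlH4 reduces F2 to the neopentyl alcohol F3; MsCl and Et3N give the mesylate F4; LiBHEt3 in refluxing THF gives the C14 methyl compound F5.
 - DDQ in wet CH2Cl2 frees the primary alcohol F6, and Dess–Martin periodinane oxidises it to 9.

2. Step 11 (C3 reduction). Hydride may instead be delivered to the α face of C3 (axial attack, anti to the axial 4β-methyl), giving the 3β-alcohol and a trans-diol.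
 Fallback, from 14 back to 18: both C–O bonds are made in one suprafacial addition.
 - 14 is converted with KN(SiMe3)2 and PhN(SO2CF3)2 into the dienyl triflate F7.
 - Pd(OAc)2, PPh3, HCO2H and Et3N reduce F7 to the ring A 1,3-diene F8.
 - Catalytic OsO4 with N-methylmorpholine N-oxide should dihydroxylate the trisubstituted C3=C4 bond from the α face, anti to C14, giving the ene-diol F9.
 - H2 with RhCl(PPh3)3 saturates C1=C2 and gives 18.

3. Step 14 (allylic oxidation). Hydrogen abstraction at C5, oxygen transfer to the C6 end of the allylic system, or attack on the angelate may erode the regioselectivity.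
 Fallback, from 20 back to 21: a closed-shell ene reaction followed by a [2,3]-shift replaces the direct oxidation.
 - Catalytic SeO2 with t-BuOOH in CH2Cl2 should hydroxylate the ring methylene next to the more substituted alkene carbon (C8), giving the allylic alcohol F10.
 - Dess–Martin periodinane oxidises F10 to 21.

**Further compounds**

F1 | step 5 | 2,2,2-trifluoroethyl 2-[(2-methyl-1,3-dioxolan-2-yl)methyl]-4-[2-(triethylsilyloxy)propan-2-yl]cyclohex-3-ene-1-carboxylate (ester cis to the C2 side chain) | O=C(OCC(F)(F)F)[C@H]1CCC(C(C)(C)O[Si](CC)(CC)CC)=C[C@H]1CC2(C)OCCO2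
F2 | step 5 | 2,2,2-trifluoroethyl 1-[(4-methoxybenzyloxy)methyl]-2-[(2-methyl-1,3-dioxolan-2-yl)methyl]-4-[2-(triethylsilyloxy)propan-2-yl]cyclohex-3-ene-1-carboxylate (ester cis to the C2 side chain) | O=C(OCC(F)(F)F)[C@@]1(COCc3ccc(OC)cc3)CCC(C(C)(C)O[Si](CC)(CC)CC)=C[C@H]1CC2(C)OCCO2
F3 | step 5 | {1-[(4-methoxybenzyloxy)methyl]-2-[(2-methyl-1,3-dioxolan-2-yl)methyl]-4-[2-(triethylsilyloxy)propan-2-yl]cyclohex-3-en-1-yl}methanol (CH2OH cis to the C2 side chain) | OC[C@@]1(COCc3ccc(OC)cc3)CCC(C(C)(C)O[Si](CC)(CC)CC)=C[C@H]1CC2(C)OCCO2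
F4 | step 5 | methanesulfonate of F3 | CS(=O)(=O)OC[C@@]1(COCc3ccc(OC)cc3)CCC(C(C)(C)O[Si](CC)(CC)CC)=C[C@H]1CC2(C)OCCO2
F5 | step 5 | 4-methoxybenzyl ether of {1-methyl-2-[(2-methyl-1,3-dioxolan-2-yl)methyl]-4-[2-(triethylsilyloxy)propan-2-yl]cyclohex-3-en-1-yl}methanol (methyl cis to the C2 side chain) | C[C@@]1(COCc3ccc(OC)cc3)CCC(C(C)(C)O[Si](CC)(CC)CC)=C[C@H]1CC2(C)OCCO2
F6 | step 5 | {1-methyl-2-[(2-methyl-1,3-dioxolan-2-yl)methyl]-4-[2-(triethylsilyloxy)propan-2-yl]cyclohex-3-en-1-yl}methanol (methyl cis to the C2 side chain) | C[C@@]1(CO)CCC(C(C)(C)O[Si](CC)(CC)CC)=C[C@H]1CC2(C)OCCO2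
F7 | step 11 | 4-methyl-11-(triethylsilyloxy)-5αH-eudesma-1,3,6-trien-3-yl trifluoromethanesulfonate | FC(F)(F)S(=O)(=O)OC=1C=C[C@]2(C)CCC(C(C)(C)O[Si](CC)(CC)CC)=C[C@H]2C=1C
F8 | step 11 | 11-(triethylsilyloxy)-5αH-eudesma-1,3,6-triene | CC1=CC=C[C@]2(C)CCC(C(C)(C)O[Si](CC)(CC)CC)=C[C@H]21
F9 | step 11 | 11-(triethylsilyloxy)-5αH-eudesma-1,6-diene-3α,4α-diol | O[C@@H]1C=C[C@]2(C)CCC(C(C)(C)O[Si](CC)(CC)CC)=C[C@H]2[C@]1(C)O
F10 | step 14 | 4α-acetoxy-8-hydroxy-11-(triethylsilyloxy)-5αH-eudesm-6-en-3α-yl (Z)-2-methylbut-2-enoate (either configuration at C8) | C/C=C(/C)C(=O)O[C@@H]1CC[C@]2(C)CC(O)C(C(C)(C)O[Si](CC)(CC)CC)=C[C@H]2[C@]1(C)OC(C)=O
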